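**Retrosynthetic overview**

- Feature: the 1-methyl-2-aminoimidazole core is read as a rearranged 3-(methylamino)-5-methyl-1,2,4-oxadiazole whose exocyclic nitrogen carries a β-aroyl enamine. The enamine N becomes N1, oxadiazole C3 becomes C2, oxadiazole N2 becomes N3, the enaminone α-carbon becomes C4 (later the carbinol carbon's attachment point) and the β-carbon becomes C5 (bearing the benzyl group); the O1–C5(CH3)–N4 arm unfolds into a C2 acetamide.
- Disconnections, backwards: carbinol C–H (asymmetric transfer hydrogenation of the ketone, last step); exocyclic amidine C–N (2-aminoimidazole plus 1-methylparabanic acid); imidazole N3–C4 (oxadiazole-to-imidazole rearrangement); enamine C–N (conjugate addition of N,5-dimethyl-1,2,4-oxadiazol-3-amine to an ynone, which fixes the regiochemistry); ynone C–C bonds (acetylide plus Weinreb amide; aryl Grignard plus methoxyallene).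
- Ring order: both benzene rings, the oxadiazole and the imidazolidinetrione are bought. The imidazole is the only ring made (step 5), at the expense of the oxadiazole. The dehydrohydantoin ring is attached intact in step 7.
- The phenol travels as a methoxymethyl ether because the addition and the rearrangement run in base. The stereocentre is made in the final step, so it never meets acid or heat.

Key step: step 5

Assumption: the facial sense of the final reduction is to be confirmed on the product; the route is written for the enantiomer of the Noyori–Ikariya catalyst that gives the (R)-carbinol.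

**Route**

Step 1
Reactants: 1 1-bromo-4-(methoxymethoxy)benzene; 2 methoxyallene (1-methoxypropa-1,2-diene)
Product: 4 1-(methoxymethoxy)-4-(prop-2-yn-1-yl)benzene, via arylmagnesium bromide 3 (not isolated)
Conditions: Mg, THF, 45 °C; then 2, CuBr (5 mol%), THF, 0 → 25 °C; aq NH4Cl
Reagents that add atoms: none
Why: Copper-catalysed SN2′ substitution of methoxyallene by an aryl Grignard reagent (attack at the CH2 terminus with loss of methoxide) is the standard route to 3-aryl-prop-1-ynes, and the methoxymethyl acetal is inert to the organomagnesium.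

Step 2
Reactants: 4 1-(methoxymethoxy)-4-(prop-2-yn-1-yl)benzene; 5 N,4-dimethoxy-N-methylbenzamide
Product: 7 1-(4-methoxyphenyl)-4-[4-(methoxymethoxy)phenyl]but-2-yn-1-one, via lithium acetylide 6 (not isolated)
Conditions: n-BuLi (1.0 equiv), THF, −78 °C; then 5, −78 → 0 °C; inverse quench into cold 0.5 M aq HCl
Reagents that add atoms: none
Why: Deprotonation of the terminal alkyne C–H and Weinreb acylation of the acetylide stop at the chelated tetrahedral adduct, so the ynone is released only in the cold acidic quench, which also protonates the liberated N,O-dimethylhydroxylamine before it can add to the ynone.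

Step 3
Reactants: 8 3-amino-5-methyl-1,2,4-oxadiazole
Product: 10 N,5-dimethyl-1,2,4-oxadiazol-3-amine, via formimidate 9 (not isolated)
Conditions: HC(OEt)3, TsOH (cat.), 130 °C, distil EtOH; concentrate; then NaBH4, EtOH, 0 → 60 °C
Reagents that add atoms: triethyl orthoformate, CCOC(OCC)OCC
Why: Orthoformate condensation to the formimidate followed by borohydride reduction is the established mono-N-methylation of weakly basic heteroarylamines and avoids the ring-nitrogen alkylation and double alkylation that methyl iodide would risk.

Step 4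
Reactants: 7 1-(4-methoxyphenyl)-4-[4-(methoxymethoxy)phenyl]but-2-yn-1-one; 10 N,5-dimethyl-1,2,4-oxadiazol-3-amine
Product: 11 (E)-1-(4-methoxyphenyl)-4-[4-(methoxymethoxy)phenyl]-3-[methyl(5-methyl-1,2,4-oxadiazol-3-yl)amino]but-2-en-1-one
Conditions: 10 (1.3 equiv), Cs2CO3 (0.3 equiv), MeCN, 0 → 25 °C; AcOH quench
Reagents that add atoms: none
Why: Base-catalysed aza-Michael addition of the N–H of 10 to the ynone (or to the allenone with which it equilibrates under the base) can place nitrogen only on the β-carbon, and proton equilibration should deliver the conjugated vinylogous amide as its more stable E isomer.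

Step 5
Reactants: 11 (E)-1-(4-methoxyphenyl)-4-[4-(methoxymethoxy)phenyl]-3-[methyl(5-methyl-1,2,4-oxadiazol-3-yl)amino]but-2-en-1-one
Product: 12 N-{4-(4-methoxybenzoyl)-5-[4-(methoxymethoxy)benzyl]-1-methyl-1H-imidazol-2-yl}acetamide
Conditions: t-BuOK (1.5 equiv), DMF, 25 → 60 °C; AcOH quench
Reagents that add atoms: none
Why: t-BuOK removes a γ-proton (ArCH2) of the vinylogous amide to give an extended enolate whose α-carbon, the carbon with the largest coefficient, attacks the pivotal oxadiazole N2 in the ring plane while the weak O1–N2 bond breaks, so that the Cα–N2 bond (imidazole C4–N3) forms, the O1–C5(CH3)–N4 arm leaves as an acetamidate on C2, and a proton shift from C4 to the exocyclic benzylidene carbon aromatises the new ring. The closest known reaction type is the base-induced Boulton–Katritzky mononuclear rearrangement of N-(1,2,4-oxadiazol-3-yl) β-enaminones to 2-acylamino-4-acylimidazoles, run here on the N-methyl congener. The imidazole ring (N-methyl nitrogen, oxadiazole C3 and N2, enaminone Cα and Cβ) closes in a 5-exo mode by intramolecular substitution at nitrogen, the departing oxygen lying outside the new ring. No stereocentre is formed. The selectivity needed is closure through Cα and not through the benzylic Cγ, which would give the 4-aryl-5-phenacyl isomer; it rests on the α-preference of extended enolates in kinetically controlled bond formation, while the placement of methyl on N1, benzyl on C5 and aroyl on C4 follows from the connectivity of 11 whatever its alkene geometry. Loss of the N–O bond and gain of an amide carbonyl and an aromatic imidazole should make the step irreversible.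

Step 6
Reactants: 12 N-{4-(4-methoxybenzoyl)-5-[4-(methoxymethoxy)benzyl]-1-methyl-1H-imidazol-2-yl}acetamide
Product: 13 [2-amino-5-(4-hydroxybenzyl)-1-methyl-1H-imidazol-4-yl](4-methoxyphenyl)methanone
Conditions: HCl (3 M in MeOH), 60 °C; then aq NaHCO3
Reagents that add atoms: none
Why: Acid-catalysed methanolysis cleaves the acylguanidine-type N-acetyl group and the methoxymethyl acetal in one operation (the formaldehyde unit being trapped as dimethoxymethane), at a stage where the molecule has neither a stereocentre nor an acid-labile carbinol.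

Step 7
Reactants: 13 [2-amino-5-(4-hydroxybenzyl)-1-methyl-1H-imidazol-4-yl](4-methoxyphenyl)methanone; 14 1-methylparabanic acid (1-methylimidazolidine-2,4,5-trione)
Product: 16 4-{[5-(4-hydroxybenzyl)-4-(4-methoxybenzoyl)-1-methyl-1H-imidazol-2-yl]amino}-1-methyl-1H-imidazole-2,5-dione, via aryl trimethylsilyl ether 15 (not isolated)
Conditions: 14 (2.5 equiv), N,O-bis(trimethylsilyl)acetamide (5 equiv), MeCN, 80 °C; then MeOH, 25 °C
Reagents that add atoms: none
Why: Silyl-mediated condensation of a 2-aminoimidazole with 1-methylparabanic acid (attack of the exocyclic amine at C4 of the O-silyl imidate with loss of silanol) is the established way to build the dehydrohydantoin of the naamidine alkaloids, the phenol being masked in the flask as its trimethylsilyl ether and the diaryl-type ketone having no α-hydrogen to silylate.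

Step 8
Reactants: 16 4-{[5-(4-hydroxybenzyl)-4-(4-methoxybenzoyl)-1-methyl-1H-imidazol-2-yl]amino}-1-methyl-1H-imidazole-2,5-dione
Product: 17 4-({4-[(R)-hydroxy(4-methoxyphenyl)methyl]-5-(4-hydroxybenzyl)-1-methyl-1H-imidazol-2-yl}amino)-1-methyl-1H-imidazole-2,5-dione (CNP0181743.1)
Conditions: RuCl(TsDPEN)(p-cymene) (3 mol%, enantiomer chosen for the configuration of 17), HCO2Na (5 equiv), H2O/MeOH (1:1), 40 °C
Reagents that add atoms: none
Why: In this Noyori–Ikariya asymmetric transfer hydrogenation of an aryl heteroaryl ketone the stereocentre is set by the catalyst, the planar p-anisyl ring being expected under the η6-p-cymene (CH/π contact) and the imidazolyl ring with its ortho benzyl group in the remote position, so that the appropriate ligand enantiomer should deliver hydride to the Si face and give the (R)-carbinol, while the near-neutral formate medium keeps the ionisable doubly benzylic alcohol from racemising.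

**Compound list**

1 | 1-bromo-4-(methoxymethoxy)benzene | COCOc1ccc(Br)cc1 | starting material
2 | methoxyallene (1-methoxypropa-1,2-diene) | COC=C=C | starting material
3 | [4-(methoxymethoxy)phenyl]magnesium bromide | COCOc1ccc([Mg]Br)cc1 | intermediate (not isolated)
4 | 1-(methoxymethoxy)-4-(prop-2-yn-1-yl)benzene | COCOc1ccc(CC#C)cc1 | intermediate
5 | N,4-dimethoxy-N-methylbenzamide | COc1ccc(C(=O)N(C)OC)cc1 | starting material
6 | lithium 3-[4-(methoxymethoxy)phenyl]prop-1-yn-1-ide | [Li]C#CCc1ccc(OCOC)cc1 | intermediate (not isolated)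
7 | 1-(4-methoxyphenyl)-4-[4-(methoxymethoxy)phenyl]but-2-yn-1-one | COCOc1ccc(CC#CC(=O)c2ccc(OC)cc2)cc1 | intermediate
8 | 3-amino-5-methyl-1,2,4-oxadiazole | Cc1nc(N)no1 | starting material
9 | ethyl (E)-N-(5-methyl-1,2,4-oxadiazol-3-yl)formimidate | CCO/C=N/c1noc(C)n1 | intermediate (not isolated)
10 | N,5-dimethyl-1,2,4-oxadiazol-3-amine | CNc1noc(C)n1 | intermediate
11 | (E)-1-(4-methoxyphenyl)-4-[4-(methoxymethoxy)phenyl]-3-[methyl(5-methyl-1,2,4-oxadiazol-3-yl)amino]but-2-en-1-one | COc1ccc(C(=O)/C=C(\Cc2ccc(OCOC)cc2)N(C)c2noc(C)n2)cc1 | intermediate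
12 | N-{4-(4-methoxybenzoyl)-5-[4-(methoxymethoxy)benzyl]-1-methyl-1H-imidazol-2-yl}acetamide | COc1ccc(C(=O)c2nc(NC(C)=O)n(C)c2Cc2ccc(OCOC)cc2)cc1 | intermediate
13 | [2-amino-5-(4-hydroxybenzyl)-1-methyl-1H-imidazol-4-yl](4-methoxyphenyl)methanone | COc1ccc(C(=O)c2nc(N)n(C)c2Cc2ccc(O)cc2)cc1 | intermediate
14 | 1-methylparabanic acid (1-methylimidazolidine-2,4,5-trione) | CN1C(=O)NC(=O)C1=O | starting material
15 | 4-{[4-(4-methoxybenzoyl)-1-methyl-5-(4-trimethylsilyloxybenzyl)-1H-imidazol-2-yl]amino}-1-methyl-1H-imidazole-2,5-dione | COc1ccc(C(=O)c2nc(NC3=NC(=O)N(C)C3=O)n(C)c2Cc2ccc(O[Si](C)(C)C)cc2)cc1 | intermediate (not isolated)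
16 | 4-{[5-(4-hydroxybenzyl)-4-(4-methoxybenzoyl)-1-methyl-1H-imidazol-2-yl]amino}-1-methyl-1H-imidazole-2,5-dione | COc1ccc(C(=O)c2nc(NC3=NC(=O)N(C)C3=O)n(C)c2Cc2ccc(O)cc2)cc1 | intermediate
17 | 4-({4-[(R)-hydroxy(4-methoxyphenyl)methyl]-5-(4-hydroxybenzyl)-1-methyl-1H-imidazol-2-yl}amino)-1-methyl-1H-imidazole-2,5-dione | COc1ccc([C@@H](O)c2nc(NC3=NC(=O)N(C)C3=O)n(C)c2Cc2ccc(O)cc2)cc1 | target

**Step count**

Total steps: 8. Longest linear sequence: 7 steps (1 → 4 → 7 → 11 → 12 → 13 → 16 → 17); step 3 is the one-step side branch.

**Steps most likely to fail**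

1. Step 5.
   - Risk: the tertiary enaminone has no N–H, so the reacting anion must be made at carbon. Ring closure may then be slower than base-induced degradation of the oxadiazole, or closure may take place through the benzylic γ-carbon instead of the α-carbon.
   - Fallback: return to the N–H form of the same rearrangement and introduce the methyl group afterwards. Ynone 7 and 3-amino-5-methyl-1,2,4-oxadiazole 8 are combined (Cs2CO3 cat., MeCN) to the hydrogen-bonded secondary enaminone (Z)-1-(4-methoxyphenyl)-4-[4-(methoxymethoxy)phenyl]-3-[(5-methyl-1,2,4-oxadiazol-3-yl)amino]but-2-en-1-one F1. Its N-deprotonated anion (t-BuOK, DMF) carries charge only on nitrogen, the α-carbon and oxygen, so γ-closure is excluded, and it should rearrange to N-{4-(4-methoxybenzoyl)-5-[4-(methoxymethoxy)benzyl]-1H-imidazol-2-yl}acetamide F2. Methylation (MeI, K2CO3, DMF) at the ring nitrogen remote from the aroyl group, the usual site for 4-acylimidazoles, then gives 12, where the route is rejoined.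

2. Step 8.
   - Risk: poor facial discrimination between two aryl-type substituents, competing hydride addition to the acylamidine C=N, or sequestration of the ruthenium by the N,N-chelating aminoimidazole–dehydrohydantoin unit.
   - Fallback: replace asymmetric induction by resolution. Ketone 16 is reduced with NaBH4 and CeCl3·7H2O in MeOH at −40 °C to the racemic carbinol F3, which is separated by preparative chromatography on a chiral stationary phase. The (R)-enantiomer is 17; the (S)-enantiomer F4 is oxidised back to 16 with MnO2 and recycled.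

3. Step 7.
   - Risk: sluggish amidine formation because the 4-aroyl group lowers the nucleophilicity of the 2-amino group, with decay of the silyl imidate on prolonged heating.
   - Fallback: reverse the order of the last two operations so that the condensing amine is the electron-rich one. Amino ketone 13 is reduced under the step 8 conditions, with the appropriate TsDPEN enantiomer, to (R)-[2-amino-5-(4-hydroxybenzyl)-1-methyl-1H-imidazol-4-yl](4-methoxyphenyl)methanol F5. This is condensed with 14 and N,O-bis(trimethylsilyl)acetamide to the bis(trimethylsilyl) ether of the target F6, and methanolysis (K2CO3 cat., MeOH, 0 °C) gives 17 directly. The cost is that the carbinol stereocentre is then exposed to the warm silylating medium, so the lowest workable temperature would be used.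

Further compounds
F1 | step 5 | (Z)-1-(4-methoxyphenyl)-4-[4-(methoxymethoxy)phenyl]-3-[(5-methyl-1,2,4-oxadiazol-3-yl)amino]but-2-en-1-one | COc1ccc(C(=O)/C=C(/Cc2ccc(OCOC)cc2)Nc2noc(C)n2)cc1
F2 | step 5 | N-{4-(4-methoxybenzoyl)-5-[4-(methoxymethoxy)benzyl]-1H-imidazol-2-yl}acetamide | COc1ccc(C(=O)c2nc(NC(C)=O)[nH]c2Cc2ccc(OCOC)cc2)cc1
F3 | step 8 | racemic 4-({4-[hydroxy(4-methoxyphenyl)methyl]-5-(4-hydroxybenzyl)-1-methyl-1H-imidazol-2-yl}amino)-1-methyl-1H-imidazole-2,5-dione | COc1ccc(C(O)c2nc(NC3=NC(=O)N(C)C3=O)n(C)c2Cc2ccc(O)cc2)cc1
F4 | step 8 | 4-({4-[(S)-hydroxy(4-methoxyphenyl)methyl]-5-(4-hydroxybenzyl)-1-methyl-1H-imidazol-2-yl}amino)-1-methyl-1H-imidazole-2,5-dione | COc1ccc([C@H](O)c2nc(NC3=NC(=O)N(C)C3=O)n(C)c2Cc2ccc(O)cc2)cc1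
F5 | step 7 | (R)-[2-amino-5-(4-hydroxybenzyl)-1-methyl-1H-imidazol-4-yl](4-methoxyphenyl)methanol | COc1ccc([C@@H](O)c2nc(N)n(C)c2Cc2ccc(O)cc2)cc1
F6 | step 7 | 4-({4-[(R)-(4-methoxyphenyl)(trimethylsilyloxy)methyl]-1-methyl-5-(4-trimethylsilyloxybenzyl)-1H-imidazol-2-yl}amino)-1-methyl-1H-imidazole-2,5-dione | COc1ccc([C@@H](O[Si](C)(C)C)c2nc(NC3=NC(=O)N(C)C3=O)n(C)c2Cc2ccc(O[Si](C)(C)C)cc2)cc1
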